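**Retrosynthetic overview**
1. Last ring: 15-membered lactone by C1–O21 macrolactonisation of the seco acid, with C17–OH left free.
2. Seco acid ⇒ open-chain tertiary nitro enal plus a 2-phosphonoacrylate: in one flask NO2→NH2, 6-exo aza-Michael at C5 (ring B), N–C22 conjugate addition and intramolecular HWE (ring A).
3. Nitro enal ⇒ B-alkyl Suzuki (C6–C5), Lindlar (15Z), CBS reduction (C17), and acetylide acylation by 4-chloro-5,6-dihydropyran-2-one (C16–C17; the ring fixes the C18=C19 geometry).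
4. Nitro alkyne ⇒ Pd-allylation of the nitronate (C9), Ohira–Bestmann alkyne, and organocatalytic Michael addition of propanal to 1-nitrocyclopentene (C13, C14).
5. Ring order: cyclopentane (bought) → piperidine B → tetrahydropyridine A → macrolactone.

Atom numbers used: C1 lactone C=O, C2=C3, C4, C5 (N–CH), C6–C8, C9 (spiro, N), C10–C12, C13, C14 (Me), C15=C16, C17 (OH), C18=C19 (Cl on C19), C20, C21 (O), C22 (N–CH2). The target is 5R,9S,13R,14S,17R,15Z,18E.

Assumption: the biosynthesis is presumed to run by aza-Michael closure of the piperidine at C5, then N–C22 bond formation to the C1–C3 acrylate unit, then O21→C1 lactonisation.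

**Step 1**
Reactants: 1 1-nitrocyclopentene; 2 propanal
Product: 3 (2R)-2-[(1R)-2-nitrocyclopentyl]propanal (both epimers at the nitro carbon)
Conditions: (S)-α,α-diphenylprolinol TMS ether (10 mol %), 4-nitrophenol (10 mol %), 2 (3 equiv), toluene, 0 °C → rt
Reagents that add atoms: propanal (2), CCC=O
Why: Hayashi–Jørgensen enamine Michael addition, in which the (S)-catalyst shields one enamine face and the nitroalkene is attacked through the usual synclinal open transition state, so C14 and C13 are set syn as (2R,1′R) in the same sense as with nitrostyrenes, while the nitro-bearing C9 stays a mixture that is erased at the nitronate stage of step 3.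

**Step 2**
Reactants: 3 (2R)-2-[(1R)-2-nitrocyclopentyl]propanal; 4 dimethyl (1-diazo-2-oxopropyl)phosphonate
Product: 5 (1R)-1-[(2R)-but-3-yn-2-yl]-2-nitrocyclopentane
Conditions: 4 (1.3 equiv), K2CO3 (3 equiv), MeOH, 0 °C → rt
Reagents that add atoms: dimethyl (1-diazo-2-oxopropyl)phosphonate (4), CC(=O)C(=[N+]=[N-])P(=O)(OC)OC
Why: Seyferth–Gilbert homologation with the Ohira–Bestmann reagent converts the aldehyde into the C15≡C16 terminal alkyne under conditions mild enough to keep the α-stereocentre C14, and the secondary nitro group only sits as its unreactive nitronate.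

**Step 3**
Reactants: 5 (1R)-1-[(2R)-but-3-yn-2-yl]-2-nitrocyclopentane; 6 allyl methyl carbonate
Product: 7 (1S,2R)-2-[(2R)-but-3-yn-2-yl]-1-nitro-1-(prop-2-en-1-yl)cyclopentane
Conditions: 6 (1.5 equiv), Pd(PPh3)4 (5 mol %), THF, rt
Reagents that add atoms: allyl methyl carbonate (6), C=CCOC(=O)OC
Why: Tsuji–Trost C-allylation of the nitronate (the methoxide released from the carbonate is the base) makes C9 quaternary, the π-allylpalladium electrophile approaching the planar nitronate anti to the branched C13 substituent so that allyl ends trans and NO2 cis to C14 and both C9 epimers of 5 converge.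

**Step 4**
Reactants: 8 dihydro-2H-pyran-2,4(3H)-dione
Product: 9 4-chloro-5,6-dihydro-2H-pyran-2-one
Conditions: (COCl)2 (1.2 equiv), DMF (cat.), CH2Cl2, 0 °C → rt
Reagents that add atoms: oxalyl chloride, ClC(=O)C(=O)Cl
Why: Chlorodehydroxylation of the enolised 1,3-dicarbonyl (a vinylogous acid) by the Vilsmeier reagent gives the vinylogous acid chloride, whose six-membered ring holds C17 and C20 cis across the future C18=C19(Cl) bond.

**Step 5**
Reactants: 7 (1S,2R)-2-[(2R)-but-3-yn-2-yl]-1-nitro-1-(prop-2-en-1-yl)cyclopentane; 9 4-chloro-5,6-dihydro-2H-pyran-2-one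
Product: 10 (3E,8R)-3-chloro-1-hydroxy-8-[(1R,2S)-2-nitro-2-(prop-2-en-1-yl)cyclopentyl]non-3-en-6-yn-5-one
Conditions: LDA (1.05 equiv), THF, −78 °C; cannulate into 9 (1.5 equiv), THF, −78 °C; H2O quench at −78 °C
Reagents that add atoms: 4-chloro-5,6-dihydro-2H-pyran-2-one (9), O=C1C=C(Cl)CCO1
Why: Acylation of the lithium acetylide by the lactone (1,2-addition, the tetrahedral lithium lactolate being stable at −78 °C and so blocking a second addition) forms C16–C17 and opens the ring to the δ-hydroxy ynone with the 18E geometry inherited from the ring.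

**Step 6**
Reactants: 10 (3E,8R)-3-chloro-1-hydroxy-8-[(1R,2S)-2-nitro-2-(prop-2-en-1-yl)cyclopentyl]non-3-en-6-yn-5-one
Product: 11 (3E,5S,8R)-3-chloro-8-[(1R,2S)-2-nitro-2-(prop-2-en-1-yl)cyclopentyl]non-3-en-6-yne-1,5-diol
Conditions: (S)-Me-CBS (0.3 equiv), catecholborane (3 equiv), CH2Cl2, −78 °C; aqueous work-up
Reagents that add atoms: none
Why: Corey–Bakshi–Shibata reduction in which the slim alkynyl arm is the small and the E-β-chlorovinyl arm the large group, so the (S)-catalyst gives the 5S propargylic alcohol (this is 17R once C15≡C16 has become an alkene), with catecholborane at −78 °C leaving the alkyne, the alkenes and the nitro group alone.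

**Step 7**
Reactants: 12 3,3-diethoxyprop-1-yne
Product: 13 (1E)-3,3-diethoxy-1-iodoprop-1-ene
Conditions: Cp2Zr(H)Cl (1.2 equiv), THF, rt; then I2, 0 °C
Reagents that add atoms: iodine, II
Why: Schwartz hydrozirconation (syn addition, zirconium on the terminal carbon) followed by iodinolysis with retention gives the E-vinyl iodide.

**Step 8**
Reactants: 11 (3E,5S,8R)-3-chloro-8-[(1R,2S)-2-nitro-2-(prop-2-en-1-yl)cyclopentyl]non-3-en-6-yne-1,5-diol; 13 (1E)-3,3-diethoxy-1-iodoprop-1-ene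
Product: 14 (3E,5S,8R)-3-chloro-8-{(1R,2S)-2-[(4E)-6,6-diethoxyhex-4-en-1-yl]-2-nitrocyclopentyl}non-3-en-6-yne-1,5-diol
Conditions: 9-BBN (3.5 equiv), THF, 0 °C → rt; then 13 (1.3 equiv), PdCl2(dppf) (5 mol %), AsPh3 (10 mol %), 3 M aq. NaOH, DMF, rt
Reagents that add atoms: (1E)-3,3-diethoxy-1-iodoprop-1-ene (13), CCOC(OCC)/C=C/I
Why: 9-BBN hydroborates only the terminal allyl group (internal alkyne and trisubstituted chloroalkene react far more slowly) and the B-alkyl Suzuki–Miyaura coupling joins C6 to C5 with retention of the E geometry, the vinyl chloride being inert to oxidative addition at room temperature.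

**Step 9**
Reactants: 14 (3E,5S,8R)-3-chloro-8-{(1R,2S)-2-[(4E)-6,6-diethoxyhex-4-en-1-yl]-2-nitrocyclopentyl}non-3-en-6-yne-1,5-diol
Product: 15 (3E,5R,6Z,8S)-3-chloro-8-{(1R,2S)-2-[(4E)-6,6-diethoxyhex-4-en-1-yl]-2-nitrocyclopentyl}nona-3,6-diene-1,5-diol
Conditions: H2 (1 atm), Lindlar catalyst, quinoline, EtOAc, rt, stopped at 1 equiv H2
Reagents that add atoms: none
Why: Lindlar semi-hydrogenation adds H2 syn to the only alkyne and so gives the 15Z olefin, the poisoned catalyst sparing the disubstituted alkene, the vinyl chloride and the tertiary nitro group.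

**Step 10**
Reactants: 15 (3E,5R,6Z,8S)-3-chloro-8-{(1R,2S)-2-[(4E)-6,6-diethoxyhex-4-en-1-yl]-2-nitrocyclopentyl}nona-3,6-diene-1,5-diol; 16 ethyl 2-(diethoxyphosphoryl)prop-2-enoate
Product: 21 (1S,2R,9a′R)-2-[(2S,3Z,5R,6E)-7-chloro-5,9-dihydroxynona-3,6-dien-2-yl]-1′,4′,7′,8′,9′,9a′-hexahydrospiro[cyclopentane-1,6′-quinolizine]-3′-carboxylic acid, via amino enal 17 (not isolated), via piperidine aldehyde 18 (not isolated), via phosphonate adduct 19 (not isolated), via ethyl ester 20 (not isolated)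
Conditions: Zn dust, AcOH, MeCN/H2O, rt; filter; DBU to pH 9, then 16 (1.5 equiv), rt; LiCl, DBU, 40 °C; then LiOH, H2O, rt; AcOH to pH 6.5
Reagents that add atoms: ethyl 2-(diethoxyphosphoryl)prop-2-enoate (16), C=C(C(=O)OCC)P(=O)(OCC)OCC; lithium hydroxide, [Li+].[OH-]
Why: Zn/AcOH reduces the tertiary nitro group while the aqueous acid unmasks the enal, the amine then closes ring B by reversible 6-exo-trig aza-Michael addition so that C5 settles with its CH2CHO arm equatorial and cis to C13 (5R), the hindered N–H adds to the phosphonoacrylate to form N–C22, the resulting phosphonate closes ring A by intramolecular Horner–Wadsworth–Emmons olefination with C2=C3 necessarily endocyclic, and LiOH saponifies the ethyl ester in the same flask.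

**Step 11**
Reactants: 21 (1S,2R,9a′R)-2-[(2S,3Z,5R,6E)-7-chloro-5,9-dihydroxynona-3,6-dien-2-yl]-1′,4′,7′,8′,9′,9a′-hexahydrospiro[cyclopentane-1,6′-quinolizine]-3′-carboxylic acid
Product: 22 target CNP0129639.4, the 15-membered C1–O21 lactone of 21
Conditions: MNBA (1.5 equiv), DMAP (6 equiv), CH2Cl2 (1 mM), rt, syringe pump (12 h)
Reagents that add atoms: none
Why: Shiina macrolactonisation through the mixed anhydride, where the primary C21–OH acylates far faster than the hindered bis-allylic C17–OH (which could only close a strained 11-membered ring), closes the 15-membered lactone without touching a stereocentre.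

**Compound list**
1 | 1-nitrocyclopentene | O=[N+]([O-])C1=CCCC1 | starting material
2 | propanal | CCC=O | starting material
3 | (2R)-2-[(1R)-2-nitrocyclopentyl]propanal (nitro carbon epimers) | C[C@@H](C=O)[C@H]1CCCC1[N+](=O)[O-] | intermediate
4 | dimethyl (1-diazo-2-oxopropyl)phosphonate | CC(=O)C(=[N+]=[N-])P(=O)(OC)OC | starting material
5 | (1R)-1-[(2R)-but-3-yn-2-yl]-2-nitrocyclopentane (nitro carbon epimers) | C[C@@H](C#C)[C@H]1CCCC1[N+](=O)[O-] | intermediate
6 | allyl methyl carbonate | C=CCOC(=O)OC | starting material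
7 | (1S,2R)-2-[(2R)-but-3-yn-2-yl]-1-nitro-1-(prop-2-en-1-yl)cyclopentane | C[C@@H](C#C)[C@H]1CCC[C@@]1(CC=C)[N+](=O)[O-] | intermediate
8 | dihydro-2H-pyran-2,4(3H)-dione | O=C1CCOC(=O)C1 | starting material
9 | 4-chloro-5,6-dihydro-2H-pyran-2-one | O=C1C=C(Cl)CCO1 | intermediate
10 | (3E,8R)-3-chloro-1-hydroxy-8-[(1R,2S)-2-nitro-2-(prop-2-en-1-yl)cyclopentyl]non-3-en-6-yn-5-one | C[C@@H](C#CC(=O)/C=C(/Cl)CCO)[C@H]1CCC[C@@]1(CC=C)[N+](=O)[O-] | intermediate
11 | (3E,5S,8R)-3-chloro-8-[(1R,2S)-2-nitro-2-(prop-2-en-1-yl)cyclopentyl]non-3-en-6-yne-1,5-diol | C[C@@H](C#C[C@@H](O)/C=C(/Cl)CCO)[C@H]1CCC[C@@]1(CC=C)[N+](=O)[O-] | intermediate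
12 | 3,3-diethoxyprop-1-yne | CCOC(OCC)C#C | starting material
13 | (1E)-3,3-diethoxy-1-iodoprop-1-ene | CCOC(OCC)/C=C/I | intermediate
14 | (3E,5S,8R)-3-chloro-8-{(1R,2S)-2-[(4E)-6,6-diethoxyhex-4-en-1-yl]-2-nitrocyclopentyl}non-3-en-6-yne-1,5-diol | C[C@@H](C#C[C@@H](O)/C=C(/Cl)CCO)[C@H]1CCC[C@@]1(CCC/C=C/C(OCC)OCC)[N+](=O)[O-] | intermediate
15 | (3E,5R,6Z,8S)-3-chloro-8-{(1R,2S)-2-[(4E)-6,6-diethoxyhex-4-en-1-yl]-2-nitrocyclopentyl}nona-3,6-diene-1,5-diol | C[C@@H](/C=C\[C@@H](O)/C=C(/Cl)CCO)[C@H]1CCC[C@@]1(CCC/C=C/C(OCC)OCC)[N+](=O)[O-] | intermediate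
16 | ethyl 2-(diethoxyphosphoryl)prop-2-enoate | C=C(C(=O)OCC)P(=O)(OCC)OCC | starting material
17 | (2E)-6-{(1S,2R)-1-amino-2-[(2S,3Z,5R,6E)-7-chloro-5,9-dihydroxynona-3,6-dien-2-yl]cyclopentyl}hex-2-enal | C[C@@H](/C=C\[C@@H](O)/C=C(/Cl)CCO)[C@H]1CCC[C@@]1(CCC/C=C/C=O)N | intermediate (not isolated)
18 | 2-{(1R,5S,7R)-1-[(2S,3Z,5R,6E)-7-chloro-5,9-dihydroxynona-3,6-dien-2-yl]-6-azaspiro[4.5]decan-7-yl}acetaldehyde | C[C@@H](/C=C\[C@@H](O)/C=C(/Cl)CCO)[C@H]1CCC[C@]12CCC[C@H](CC=O)N2 | intermediate (not isolated)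
19 | ethyl 3-{(1R,5S,7R)-1-[(2S,3Z,5R,6E)-7-chloro-5,9-dihydroxynona-3,6-dien-2-yl]-7-(2-oxoethyl)-6-azaspiro[4.5]decan-6-yl}-2-(diethoxyphosphoryl)propanoate (C2 epimers) | C[C@@H](/C=C\[C@@H](O)/C=C(/Cl)CCO)[C@H]1CCC[C@]12CCC[C@H](CC=O)N2CC(C(=O)OCC)P(=O)(OCC)OCC | intermediate (not isolated)
20 | ethyl (1S,2R,9a′R)-2-[(2S,3Z,5R,6E)-7-chloro-5,9-dihydroxynona-3,6-dien-2-yl]-1′,4′,7′,8′,9′,9a′-hexahydrospiro[cyclopentane-1,6′-quinolizine]-3′-carboxylate | C[C@@H](/C=C\[C@@H](O)/C=C(/Cl)CCO)[C@H]1CCC[C@]12CCC[C@@H]3CC=C(C(=O)OCC)CN23 | intermediate (not isolated)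
21 | (1S,2R,9a′R)-2-[(2S,3Z,5R,6E)-7-chloro-5,9-dihydroxynona-3,6-dien-2-yl]-1′,4′,7′,8′,9′,9a′-hexahydrospiro[cyclopentane-1,6′-quinolizine]-3′-carboxylic acid | C[C@@H](/C=C\[C@@H](O)/C=C(/Cl)CCO)[C@H]1CCC[C@]12CCC[C@@H]3CC=C(C(=O)O)CN23 | intermediate
22 | CNP0129639.4, (5R,9S,13R,14S,15Z,17R,18E) 15-membered C1–O21 lactone of 21 | C[C@H]1/C=C\[C@@H](O)/C=C(/Cl)CCOC(=O)C2=CC[C@H]3CCC[C@]4(CCC[C@H]14)N3C2 | target

**Step count**
Total steps: 11. Longest linear sequence: 9 (steps 1, 2, 3, 5, 6, 8, 9, 10, 11).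

**Steps most likely to fail, with fallbacks**

Step 5 (acetylide acylation by the chloro-lactone). The acetylide may attack C4 of 9 with loss of chloride, or merely enolise it. The coupling is then moved to the aldehyde oxidation level. Setting out from 9, DIBAL-H (CH2Cl2, −78 °C) gives the lactol 4-chloro-5,6-dihydro-2H-pyran-2-ol F1. Its magnesium salt (i-PrMgCl) reacts through the open hydroxy-enal with the lithium acetylide of 7 to give the C5-epimeric diol (3E,5RS,8R)-3-chloro-8-[(1R,2S)-2-nitro-2-(prop-2-en-1-yl)cyclopentyl]non-3-en-6-yne-1,5-diol F2. MnO2 (CH2Cl2, rt) oxidises only the doubly activated secondary carbinol, and the route is rejoined at 10.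

Step 10 (reductive double ring closure). The hindered N–H of 18 may not add to 16, or the olefination may stall. Ring A is then closed by metathesis instead of by olefination. Setting out from 18 (made as in step 10), Ph3P=CH2 (THF, −78 → 0 °C) gives the C5-allyl piperidine (3E,5R,6Z,8S)-3-chloro-8-[(1R,5S,7R)-7-(prop-2-en-1-yl)-6-azaspiro[4.5]decan-1-yl]nona-3,6-diene-1,5-diol F3. N-alkylation with ethyl 2-(bromomethyl)acrylate (K2CO3, MeCN) still forms the N–C22 bond and gives the diene ethyl 2-({(1R,5S,7R)-1-[(2S,3Z,5R,6E)-7-chloro-5,9-dihydroxynona-3,6-dien-2-yl]-7-(prop-2-en-1-yl)-6-azaspiro[4.5]decan-6-yl}methyl)prop-2-enoate F4. Ring-closing metathesis (Grubbs II, CSA, CH2Cl2, 40 °C) makes C2=C3 and returns to the route at 20, which is saponified to 21 as in step 10.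

Step 11 (macrolactonisation with C17–OH free). Acyl activation may give oligomers or acylate C17–OH. The ring is then closed from the other side. Setting out from 21, a Mitsunobu macrolactonisation (PPh3, DIAD, toluene, 1 mM, 0 °C → rt) activates the primary C21–OH as its oxyphosphonium salt. The carboxylate forms the O–C21 bond by SN2 at the unhindered primary carbon and arrives directly at 22 (new compounds: none F0).

**Further compounds**
F1 | step 5 | 4-chloro-5,6-dihydro-2H-pyran-2-ol | OC1C=C(Cl)CCO1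
F2 | step 5 | (3E,5RS,8R)-3-chloro-8-[(1R,2S)-2-nitro-2-(prop-2-en-1-yl)cyclopentyl]non-3-en-6-yne-1,5-diol | C[C@@H](C#CC(O)/C=C(/Cl)CCO)[C@H]1CCC[C@@]1(CC=C)[N+](=O)[O-]
F3 | step 10 | (3E,5R,6Z,8S)-3-chloro-8-[(1R,5S,7R)-7-(prop-2-en-1-yl)-6-azaspiro[4.5]decan-1-yl]nona-3,6-diene-1,5-diol | C[C@@H](/C=C\[C@@H](O)/C=C(/Cl)CCO)[C@H]1CCC[C@]12CCC[C@H](CC=C)N2
F4 | step 10 | ethyl 2-({(1R,5S,7R)-1-[(2S,3Z,5R,6E)-7-chloro-5,9-dihydroxynona-3,6-dien-2-yl]-7-(prop-2-en-1-yl)-6-azaspiro[4.5]decan-6-yl}methyl)prop-2-enoate | C[C@@H](/C=C\[C@@H](O)/C=C(/Cl)CCO)[C@H]1CCC[C@]12CCC[C@H](CC=C)N2CC(=C)C(=O)OCC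
F0 | step 11 | none | none
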